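**Plan**

- Numbering: ring A is the butenolide (O1, C2–C5) with exocyclic C6, C7 is the methyl-bearing stereocentre, C10=C11 the chain alkene, C12–C14 the propylene link, ring B the central furan (O1', C2'–C5'), ring C the terminal 3-furyl ring.
- Enabling feature: ring B carries the chain at C4' and a CH2–ring C unit at C2', which is the pattern a Z-enynol with ring C on its alkyne terminus gives once O1' closes onto C2' and the ring aromatizes.
- Retrosynthetic cuts, in order: the sulfate O–S bond; C6–C7 (sp2–sp3 coupling of an E-iodomethylidene tetronate with a C7 zinc reagent); O1'–C2' of ring B; the C3'-side enyne bond (Sonogashira); C14–C4' (carbomagnesiation); C12–C13 (orthoester Claisen).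
- Forward: the C7–C14 chain grows from (R)-γ-valerolactone, ring C is attached as 3-ethynylfuran, ring B is closed on the enynol, ring A (made separately by iodolactonization) is joined last, then sulfation.
- Stereochemistry: C7 comes from (R)-γ-valerolactone, is inverted once on iodination and then retained in the coupling. E-C10=C11 comes from the chair Claisen transition state; E-C5=C6 from anti iodolactonization followed by a geometry-retaining coupling.

Key step: step 11

Remark: the target is drawn as the neutral hydrogen sulfate, so the last step is written to end with a cold proton exchange of the first-formed pyridinium salt; the free acid would be kept cold and handled promptly.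

**Route**

Step 1
Reactants: 1 (R)-γ-valerolactone
Product: 2 (4R)-4-hydroxy-N-methoxy-N-methylpentanamide
Conditions: MeNH(OMe)·HCl, AlMe3, CH2Cl2, 0 °C → rt
Reagents that add atoms: N,O-dimethylhydroxylamine hydrochloride, CNOC.Cl
Why: Weinreb aminolysis of the lactone by the aluminium amide formed from AlMe3 and the amine salt opens the ring without touching C7, whose R configuration is carried through unchanged.

Step 2
Reactants: 2 (4R)-4-hydroxy-N-methoxy-N-methylpentanamide
Product: 3 (4R)-4-[(tert-butyldimethylsilyl)oxy]-N-methoxy-N-methylpentanamide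
Conditions: TBSCl, imidazole, DMF, rt
Reagents that add atoms: tert-butyldimethylsilyl chloride, CC(C)(C)[Si](C)(C)Cl
Why: Standard silyl ether formation caps the secondary hydroxyl, which stops relactonization and protects the C7 oxygen through the organometallic steps.

Step 3
Reactants: 3 (4R)-4-[(tert-butyldimethylsilyl)oxy]-N-methoxy-N-methylpentanamide
Product: 4 (4R)-4-[(tert-butyldimethylsilyl)oxy]pentanal
Conditions: i-Bu2AlH, THF, −78 °C
Reagents that add atoms: none
Why: Partial hydride reduction of the Weinreb amide stops at the chelated aluminium hemiaminal, which releases the aldehyde only on work-up.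

Step 4
Reactants: 4 (4R)-4-[(tert-butyldimethylsilyl)oxy]pentanal; 5 isopropenylmagnesium bromide
Product: 6 (6R)-6-[(tert-butyldimethylsilyl)oxy]-2-methylhept-1-en-3-ol (both C3 epimers)
Conditions: THF, −78 → 0 °C
Reagents that add atoms: none
Why: Grignard 1,2-addition to the aldehyde gives the isopropenyl carbinol; the new carbinol centre forms without control and is erased in the following rearrangement.

Step 5
Reactants: 6 (6R)-6-[(tert-butyldimethylsilyl)oxy]-2-methylhept-1-en-3-ol; 7 triethyl orthoacetate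
Product: 9 ethyl (4E,8R)-8-[(tert-butyldimethylsilyl)oxy]-4-methylnon-4-enoate, via mixed ketene acetal 8 (not isolated)
Conditions: EtCO2H (cat.), neat 7, 140 °C, EtOH distilled off
Reagents that add atoms: none
Why: Johnson–Claisen rearrangement through a chair transition state with the C7-bearing chain equatorial forms the C12–C13 bond and the E trisubstituted C10=C11 alkene while removing the carbinol centre.

Step 6
Reactants: 9 ethyl (4E,8R)-8-[(tert-butyldimethylsilyl)oxy]-4-methylnon-4-enoate
Product: 10 (4E,8R)-8-[(tert-butyldimethylsilyl)oxy]-4-methylnon-4-en-1-ol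
Conditions: LiAlH4, Et2O, 0 °C
Reagents that add atoms: none
Why: LiAlH4 reduction of the ester to the primary alcohol leaves the isolated alkene and the silyl ether untouched.

Step 7
Reactants: 10 (4E,8R)-8-[(tert-butyldimethylsilyl)oxy]-4-methylnon-4-en-1-ol
Product: 11 {[(2R,5E)-9-bromo-6-methylnon-5-en-2-yl]oxy}(tert-butyl)dimethylsilane
Conditions: CBr4, PPh3, CH2Cl2, 0 °C
Reagents that add atoms: carbon tetrabromide, BrC(Br)(Br)Br
Why: Appel bromination converts the primary alcohol to the bromide under neutral conditions that the silyl ether and alkene tolerate.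

Step 8
Reactants: 11 {[(2R,5E)-9-bromo-6-methylnon-5-en-2-yl]oxy}(tert-butyl)dimethylsilane; 12 propargyl alcohol
Product: 16 (6E,10R)-10-[(tert-butyldimethylsilyl)oxy]-2-[(Z)-iodomethylidene]-6-methylundec-6-en-1-ol, via chloromagnesium prop-2-yn-1-olate 13 (not isolated), via Grignard reagent 14 (not isolated), via cyclic alkenylmagnesium alkoxide 15 (not isolated)
Conditions: 11: Mg, THF, 45 °C; 12: MeMgCl (1.0 equiv), THF, 0 °C; combine, CuI (10 mol %), −10 °C → rt; then I2, THF, −20 → 0 °C
Reagents that add atoms: iodine, II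
Why: CuI-catalysed anti carbomagnesiation of the propargylic magnesium alkoxide places the chain on the internal alkyne carbon and magnesium on the terminal carbon cis to the CH2O group in a five-membered chelate, and iodinolysis of that C–Mg bond with retention gives the Z iodide.

Step 9
Reactants: 17 furan-3-carbaldehyde
Product: 18 3-ethynylfuran
Conditions: MeC(O)C(N2)P(O)(OMe)2, K2CO3, MeOH, 0 °C → rt; product kept as an Et2O solution
Reagents that add atoms: dimethyl (1-diazo-2-oxopropyl)phosphonate, COP(=O)(OC)C(=[N+]=[N-])C(C)=O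
Why: Ohira–Bestmann (Seyferth–Gilbert) homologation turns the aldehyde into the terminal alkyne under mild carbonate conditions that ring C tolerates.

Step 10
Reactants: 16 (6E,10R)-10-[(tert-butyldimethylsilyl)oxy]-2-[(Z)-iodomethylidene]-6-methylundec-6-en-1-ol; 18 3-ethynylfuran
Product: 19 (2Z,6E,10R)-10-[(tert-butyldimethylsilyl)oxy]-2-[3-(furan-3-yl)prop-2-yn-1-ylidene]-6-methylundec-6-en-1-ol
Conditions: PdCl2(PPh3)2 (3 mol %), CuI (6 mol %), Et3N, THF, rt
Reagents that add atoms: none
Why: Sonogashira coupling of the alkenyl iodide with the terminal alkyne proceeds with retention of the Z geometry and tolerates the free hydroxyl.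

Step 11
Reactants: 19 (2Z,6E,10R)-10-[(tert-butyldimethylsilyl)oxy]-2-[3-(furan-3-yl)prop-2-yn-1-ylidene]-6-methylundec-6-en-1-ol
Product: 21 tert-butyl({(2R,5E)-9-[5-(furan-3-ylmethyl)furan-3-yl]-6-methylnon-5-en-2-yl}oxy)dimethylsilane, via 2-furylmethylidene-2,5-dihydrofuran 20 (not isolated)
Conditions: AgNO3 on silica gel (10 wt %, 0.2 equiv), hexanes, rt, dark
Reagents that add atoms: none
Why: Monovalent silver binds the alkyne of 19, the allylic hydroxyl adds anti to the alkyne carbon nearer the alkene, and protodemetalation gives the ylidene dihydrofuran 20; a proton shift then pulls the exocyclic double bond into the ring, so the alkyne carbon next to ring C ends as the CH2 bridge between rings B and C. The closest known reaction type is the cycloisomerization of (Z)-2-en-4-yn-1-ols (β-alkynyl allylic alcohols) to furans on AgNO3-impregnated silica gel. Ring B closes in the 5-exo-dig mode through the new O1'–C2' bond. No stereocentre is created, and the 2,4-pattern cannot vary because the chain is already bonded to the alkene carbon that becomes C4'. The selectivity required is O-attack at C2' over 6-endo attack at the furyl-substituted carbon; the Z alkene holds the hydroxyl one short tether from C2', and the gain of furan aromaticity removes the 5-exo product from any equilibrium. The medium is close to neutral and free of protic acid, so the silyl ether, the C10=C11 alkene and ring C should pass through unchanged.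

Step 12
Reactants: 21 tert-butyl({(2R,5E)-9-[5-(furan-3-ylmethyl)furan-3-yl]-6-methylnon-5-en-2-yl}oxy)dimethylsilane
Product: 22 (2R,5E)-9-[5-(furan-3-ylmethyl)furan-3-yl]-6-methylnon-5-en-2-ol
Conditions: n-Bu4NF, THF, 0 °C → rt
Reagents that add atoms: none
Why: Fluoride-mediated desilylation frees the C7 hydroxyl without affecting the furans or the alkene.

Step 13
Reactants: 22 (2R,5E)-9-[5-(furan-3-ylmethyl)furan-3-yl]-6-methylnon-5-en-2-ol
Product: 23 2-(furan-3-ylmethyl)-4-[(4E,8S)-8-iodo-4-methylnon-4-en-1-yl]furan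
Conditions: PPh3, I2, N-methylimidazole, CH2Cl2, −10 °C, dark
Reagents that add atoms: iodine, II
Why: Appel-type iodination displaces the activated oxyphosphonium in an SN2 sense, so the R alcohol gives the S iodide; low temperature and the amine buffer limit iodide exchange and hence racemization.

Step 14
Reactants: 24 methyl propanoate; 25 3-(trimethylsilyl)prop-2-ynal
Product: 27 methyl 3-hydroxy-2-methyl-5-(trimethylsilyl)pent-4-ynoate (racemic, both diastereomers), via lithium enolate 26 (not isolated)
Conditions: LiN(i-Pr)2, THF, −78 °C; then 25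
Reagents that add atoms: none
Why: Lithium enolate aldol addition to the ynal assembles C2–C6 of ring A; both new stereocentres become sp2 later, so no control is needed.

Step 15
Reactants: 27 methyl 3-hydroxy-2-methyl-5-(trimethylsilyl)pent-4-ynoate
Product: 28 3-hydroxy-2-methylpent-4-ynoic acid (racemic, both diastereomers)
Conditions: LiOH, THF/MeOH/H2O, 0 °C → rt; then 1 M HCl
Reagents that add atoms: lithium hydroxide, [Li+].[OH-]
Why: Saponification of the methyl ester with concurrent hydroxide-induced cleavage of the alkynyl C–Si bond gives the free terminal ynoic acid.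

Step 16
Reactants: 28 3-hydroxy-2-methylpent-4-ynoic acid
Product: 29 (5E)-4-hydroxy-5-(iodomethylidene)-3-methyloxolan-2-one (racemic, both diastereomers)
Conditions: I2, NaHCO3, MeCN, 0 °C, dark
Reagents that add atoms: iodine, II
Why: Iodolactonization of the 4-pentynoic acid closes ring A 5-exo-dig by anti addition of carboxylate oxygen and iodine across the alkyne, which places iodine trans to O1 and so fixes the E geometry of C5=C6.

Step 17
Reactants: 29 (5E)-4-hydroxy-5-(iodomethylidene)-3-methyloxolan-2-one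
Product: 30 (5E)-4-hydroxy-5-(iodomethylidene)-3-methylfuran-2(5H)-one
Conditions: Dess–Martin periodinane (1.1 equiv), CH2Cl2, 0 °C → rt
Reagents that add atoms: none
Why: Dess–Martin oxidation of the β-hydroxy lactone gives the β-keto lactone, which exists as the enol (tetronic acid) and thereby removes both ring stereocentres.

Step 18
Reactants: 30 (5E)-4-hydroxy-5-(iodomethylidene)-3-methylfuran-2(5H)-one
Product: 31 (5E)-5-(iodomethylidene)-4-methoxy-3-methylfuran-2(5H)-one
Conditions: Me3SiCHN2, MeOH/toluene, 0 °C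
Reagents that add atoms: trimethylsilyldiazomethane, C[Si](C)(C)C=[N+]=[N-]
Why: O-methylation of the vinylogous acid by diazomethane released from Me3SiCHN2 in methanol is expected at O4, the position that keeps the conjugated butenolide.

Step 19
Reactants: 23 2-(furan-3-ylmethyl)-4-[(4E,8S)-8-iodo-4-methylnon-4-en-1-yl]furan; 31 (5E)-5-(iodomethylidene)-4-methoxy-3-methylfuran-2(5H)-one
Product: 34 (5E)-5-{(2S,5E)-9-[5-(furan-3-ylmethyl)furan-3-yl]-2,6-dimethylnon-5-en-1-ylidene}-4-methoxy-3-methylfuran-2(5H)-one, via secondary alkyllithium 32 (not isolated), via mixed dialkylzinc 33 (not isolated)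
Conditions: 23 added to t-BuLi (2.2 equiv), pentane/Et2O 3:2, −100 °C, 10 s; Me3SiCH2ZnBr·LiBr, THF, −100 → −25 °C; then 31, [Pd(μ-I)(P(t-Bu)3)]2 (3 mol %), −25 °C → rt
Reagents that add atoms: none
Why: Iodine–lithium exchange at −100 °C occurs with retention, immediate transmetalation gives a configurationally stable secondary alkylzinc, and its palladium-catalysed Negishi coupling with the alkenyl iodide retains configuration at both carbons, so C7 becomes S and C5=C6 stays E (stereoretentive Negishi coupling of a chiral secondary alkylzinc).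

Step 20
Reactants: 34 (5E)-5-{(2S,5E)-9-[5-(furan-3-ylmethyl)furan-3-yl]-2,6-dimethylnon-5-en-1-ylidene}-4-methoxy-3-methylfuran-2(5H)-one
Product: 36 (5E)-5-{(2S,5E)-9-[5-(furan-3-ylmethyl)furan-3-yl]-2,6-dimethylnon-5-en-1-ylidene}-4-hydroxy-3-methylfuran-2(5H)-one, via lithium tetronate 35 (not isolated)
Conditions: LiCl, DMSO, 60 °C; then 0.5 M HCl, 0 °C
Reagents that add atoms: none
Why: Chloride attacks the O-methyl carbon in an SN2 dealkylation (Krapcho-type) and releases the tetronate anion as leaving group, a method that avoids strong acids and soft nucleophiles that could add to C6.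

Step 21
Reactants: 36 (5E)-5-{(2S,5E)-9-[5-(furan-3-ylmethyl)furan-3-yl]-2,6-dimethylnon-5-en-1-ylidene}-4-hydroxy-3-methylfuran-2(5H)-one
Product: 38 (2E)-2-{(2S,5E)-9-[5-(furan-3-ylmethyl)furan-3-yl]-2,6-dimethylnon-5-en-1-ylidene}-4-methyl-5-oxo-2,5-dihydrofuran-3-yl hydrogen sulfate (CNP0018233.1), via pyridinium sulfate salt 37 (not isolated)
Conditions: SO3·pyridine (1.5 equiv), pyridine, 0 °C → rt; then cation-exchange resin (H+ form), MeOH, 0 °C
Reagents that add atoms: sulfur trioxide–pyridine complex, O=S(=O)([O-])[n+]1ccccc1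
Why: O-sulfation of the acidic enol by the SO3–pyridine complex is expected to be much faster at 0 °C than C-sulfonation of the furans, and cold proton exchange of the pyridinium salt gives the hydrogen sulfate.

**Compound list**

1 | (R)-γ-valerolactone, (5R)-5-methyloxolan-2-one | C[C@@H]1CCC(=O)O1 | starting material
2 | (4R)-4-hydroxy-N-methoxy-N-methylpentanamide | C[C@@H](O)CCC(=O)N(C)OC | intermediate
3 | (4R)-4-[(tert-butyldimethylsilyl)oxy]-N-methoxy-N-methylpentanamide | C[C@@H](O[Si](C)(C)C(C)(C)C)CCC(=O)N(C)OC | intermediate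
4 | (4R)-4-[(tert-butyldimethylsilyl)oxy]pentanal | C[C@@H](O[Si](C)(C)C(C)(C)C)CCC=O | intermediate
5 | isopropenylmagnesium bromide | CC(=C)[Mg]Br | starting material
6 | (6R)-6-[(tert-butyldimethylsilyl)oxy]-2-methylhept-1-en-3-ol, both C3 epimers | C[C@@H](O[Si](C)(C)C(C)(C)C)CCC(O)C(C)=C | intermediate
7 | triethyl orthoacetate | CCOC(C)(OCC)OCC | starting material
8 | mixed ketene acetal, 1-ethoxyvinyl ether of 6 | C[C@@H](O[Si](C)(C)C(C)(C)C)CCC(OC(=C)OCC)C(C)=C | intermediate
9 | ethyl (4E,8R)-8-[(tert-butyldimethylsilyl)oxy]-4-methylnon-4-enoate | C[C@@H](O[Si](C)(C)C(C)(C)C)CC/C=C(\C)CCC(=O)OCC | intermediate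
10 | (4E,8R)-8-[(tert-butyldimethylsilyl)oxy]-4-methylnon-4-en-1-ol | C[C@@H](O[Si](C)(C)C(C)(C)C)CC/C=C(\C)CCCO | intermediate
11 | {[(2R,5E)-9-bromo-6-methylnon-5-en-2-yl]oxy}(tert-butyl)dimethylsilane | C[C@@H](O[Si](C)(C)C(C)(C)C)CC/C=C(\C)CCCBr | intermediate
12 | propargyl alcohol, prop-2-yn-1-ol | OCC#C | starting material
13 | chloromagnesium prop-2-yn-1-olate | C#CCO[Mg]Cl | intermediate
14 | Grignard reagent of 11, [(4E,8R)-8-(TBSO)-4-methylnon-4-en-1-yl]magnesium bromide | C[C@@H](O[Si](C)(C)C(C)(C)C)CC/C=C(\C)CCC[Mg]Br | intermediate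
15 | cyclic alkenylmagnesium alkoxide, 2,5-dihydro-1,2-oxamagnesole with the chain on C4 | C[C@@H](O[Si](C)(C)C(C)(C)C)CC/C=C(\C)CCCC1=C[Mg]OC1 | intermediate
16 | (6E,10R)-10-[(tert-butyldimethylsilyl)oxy]-2-[(Z)-iodomethylidene]-6-methylundec-6-en-1-ol | C[C@@H](O[Si](C)(C)C(C)(C)C)CC/C=C(\C)CCC/C(CO)=C/I | intermediate
17 | furan-3-carbaldehyde | O=Cc1ccoc1 | starting material
18 | 3-ethynylfuran | C#Cc1ccoc1 | intermediate
19 | (2Z,6E,10R)-10-[(tert-butyldimethylsilyl)oxy]-2-[3-(furan-3-yl)prop-2-yn-1-ylidene]-6-methylundec-6-en-1-ol | C[C@@H](O[Si](C)(C)C(C)(C)C)CC/C=C(\C)CCC/C(CO)=C/C#Cc1ccoc1 | intermediate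
20 | (2Z)-2-(furan-3-ylmethylidene)-4-[(4E,8R)-8-(TBSO)-4-methylnon-4-en-1-yl]-2,5-dihydrofuran | C[C@@H](O[Si](C)(C)C(C)(C)C)CC/C=C(\C)CCCC1=C/C(=C/c2ccoc2)OC1 | intermediate
21 | tert-butyl({(2R,5E)-9-[5-(furan-3-ylmethyl)furan-3-yl]-6-methylnon-5-en-2-yl}oxy)dimethylsilane | C[C@@H](O[Si](C)(C)C(C)(C)C)CC/C=C(\C)CCCc1coc(Cc2ccoc2)c1 | intermediate
22 | (2R,5E)-9-[5-(furan-3-ylmethyl)furan-3-yl]-6-methylnon-5-en-2-ol | C[C@@H](O)CC/C=C(\C)CCCc1coc(Cc2ccoc2)c1 | intermediate
23 | 2-(furan-3-ylmethyl)-4-[(4E,8S)-8-iodo-4-methylnon-4-en-1-yl]furan | C[C@H](I)CC/C=C(\C)CCCc1coc(Cc2ccoc2)c1 | intermediate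
24 | methyl propanoate | CCC(=O)OC | starting material
25 | 3-(trimethylsilyl)prop-2-ynal | C[Si](C)(C)C#CC=O | starting material
26 | lithium enolate of methyl propanoate | CC=C(OC)O[Li] | intermediate
27 | methyl 3-hydroxy-2-methyl-5-(trimethylsilyl)pent-4-ynoate, racemic, both diastereomers | COC(=O)C(C)C(O)C#C[Si](C)(C)C | intermediate
28 | 3-hydroxy-2-methylpent-4-ynoic acid, racemic, both diastereomers | CC(C(O)C#C)C(=O)O | intermediate
29 | (5E)-4-hydroxy-5-(iodomethylidene)-3-methyloxolan-2-one, racemic, both diastereomers | CC1C(O)/C(=C\I)OC1=O | intermediate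
30 | (5E)-4-hydroxy-5-(iodomethylidene)-3-methylfuran-2(5H)-one | CC1=C(O)/C(=C\I)OC1=O | intermediate
31 | (5E)-5-(iodomethylidene)-4-methoxy-3-methylfuran-2(5H)-one | CC1=C(OC)/C(=C\I)OC1=O | intermediate
32 | {(2S,5E)-9-[5-(furan-3-ylmethyl)furan-3-yl]-6-methylnon-5-en-2-yl}lithium | C[C@H]([Li])CC/C=C(\C)CCCc1coc(Cc2ccoc2)c1 | intermediate
33 | {(2S,5E)-9-[5-(furan-3-ylmethyl)furan-3-yl]-6-methylnon-5-en-2-yl}[(trimethylsilyl)methyl]zinc | C[C@H]([Zn]C[Si](C)(C)C)CC/C=C(\C)CCCc1coc(Cc2ccoc2)c1 | intermediate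
34 | (5E)-5-{(2S,5E)-9-[5-(furan-3-ylmethyl)furan-3-yl]-2,6-dimethylnon-5-en-1-ylidene}-4-methoxy-3-methylfuran-2(5H)-one | CC1=C(OC)/C(=C\[C@@H](C)CC/C=C(\C)CCCc2coc(Cc3ccoc3)c2)OC1=O | intermediate
35 | lithium salt of 36 (lithium tetronate) | [Li+].CC1=C([O-])/C(=C\[C@@H](C)CC/C=C(\C)CCCc2coc(Cc3ccoc3)c2)OC1=O | intermediate
36 | (5E)-5-{(2S,5E)-9-[5-(furan-3-ylmethyl)furan-3-yl]-2,6-dimethylnon-5-en-1-ylidene}-4-hydroxy-3-methylfuran-2(5H)-one | CC1=C(O)/C(=C\[C@@H](C)CC/C=C(\C)CCCc2coc(Cc3ccoc3)c2)OC1=O | intermediate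
37 | pyridinium salt of 38 | CC1=C(OS(=O)(=O)[O-])/C(=C\[C@@H](C)CC/C=C(\C)CCCc2coc(Cc3ccoc3)c2)OC1=O.c1cc[nH+]cc1 | intermediate
38 | (2E)-2-{(2S,5E)-9-[5-(furan-3-ylmethyl)furan-3-yl]-2,6-dimethylnon-5-en-1-ylidene}-4-methyl-5-oxo-2,5-dihydrofuran-3-yl hydrogen sulfate, CNP0018233.1 | CC1=C(OS(=O)(=O)O)/C(=C\[C@@H](C)CC/C=C(\C)CCCc2coc(Cc3ccoc3)c2)OC1=O | target

**Step count**

Total: 21 steps. Longest linear sequence: 15 steps (steps 1–8, 10–13, 19–21). Side branches: step 9 (alkyne) and steps 14–18 (ring A).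

**Steps most likely to fail**

Step 19. The secondary alkyllithium may lose its C7 configuration before zinc capture, t-BuLi may deprotonate a furan, and the secondary alkylpalladium may chain-walk by β-hydride elimination. The fallback replaces the short-lived lithium species with an isolable, configurationally stable tin nucleophile. It sets out from alcohol 22, which with MsCl and Et3N should give (2R,5E)-9-[5-(furan-3-ylmethyl)furan-3-yl]-6-methylnon-5-en-2-yl methanesulfonate F1. Displacement with lithium 5-aza-1-stannabicyclo[3.3.3]undecan-1-ide (from the chlorostannatrane and lithium naphthalenide, THF, −78 °C) should proceed with inversion to the (S)-alkylstannatrane 1-{(2S,5E)-9-[5-(furan-3-ylmethyl)furan-3-yl]-6-methylnon-5-en-2-yl}-5-aza-1-stannabicyclo[3.3.3]undecane F2. A stereoretentive Stille coupling of F2 with iodide 31 (Pd(dba)2, a bulky electron-poor biarylphosphine, CuCl, KF, MeCN, 60 °C) comes back to the route at 34.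

Step 17. Once the ring is a vinylogous acid, the iodomethylidene group may isomerise to the Z form by acid- or iodide-promoted addition–elimination, and C3 may be over-oxidised. The fallback postpones the oxidation until the iodine is gone. It sets out from 29, which with TBSOTf and 2,6-lutidine should give (5E)-4-[(tert-butyldimethylsilyl)oxy]-5-(iodomethylidene)-3-methyloxolan-2-one F3. Coupling of F3 with zinc reagent 33 under the step 19 conditions should give (5E)-4-[(tert-butyldimethylsilyl)oxy]-5-{(2S,5E)-9-[5-(furan-3-ylmethyl)furan-3-yl]-2,6-dimethylnon-5-en-1-ylidene}-3-methyloxolan-2-one F4. Buffered HF·pyridine (THF, 0 °C) should then free (5E)-5-{(2S,5E)-9-[5-(furan-3-ylmethyl)furan-3-yl]-2,6-dimethylnon-5-en-1-ylidene}-4-hydroxy-3-methyloxolan-2-one F5. Dess–Martin oxidation of F5 comes back to the route at 36, so steps 18 and 20 are not needed.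

Step 20. A tetronate without a 3-acyl group may dealkylate slowly, and at the temperatures then needed the strained E exocyclic alkene may isomerise or take up chloride at C6. The fallback changes the O4 protecting group to one that leaves by fluoride-triggered fragmentation at 0 °C. It sets out from 30, which under Mitsunobu conditions (2-(trimethylsilyl)ethanol, PPh3 premixed with DIAD, THF, 0 °C) should give (5E)-5-(iodomethylidene)-3-methyl-4-[2-(trimethylsilyl)ethoxy]furan-2(5H)-one F6. Coupling of F6 with zinc reagent 33 as in step 19 should give (5E)-5-{(2S,5E)-9-[5-(furan-3-ylmethyl)furan-3-yl]-2,6-dimethylnon-5-en-1-ylidene}-3-methyl-4-[2-(trimethylsilyl)ethoxy]furan-2(5H)-one F7. Treatment of F7 with n-Bu4NF (THF, 0 °C) and mild acidification comes back to the route at 36.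

Further compounds
F1 | step 19 | (2R,5E)-9-[5-(furan-3-ylmethyl)furan-3-yl]-6-methylnon-5-en-2-yl methanesulfonate | C[C@@H](OS(C)(=O)=O)CC/C=C(\C)CCCc1coc(Cc2ccoc2)c1
F2 | step 19 | 1-{(2S,5E)-9-[5-(furan-3-ylmethyl)furan-3-yl]-6-methylnon-5-en-2-yl}-5-aza-1-stannabicyclo[3.3.3]undecane | C[C@H]([Sn]12CCCN(CCC1)CCC2)CC/C=C(\C)CCCc1coc(Cc2ccoc2)c1
F3 | step 17 | (5E)-4-[(tert-butyldimethylsilyl)oxy]-5-(iodomethylidene)-3-methyloxolan-2-one | CC1C(O[Si](C)(C)C(C)(C)C)/C(=C\I)OC1=O
F4 | step 17 | (5E)-4-[(tert-butyldimethylsilyl)oxy]-5-{(2S,5E)-9-[5-(furan-3-ylmethyl)furan-3-yl]-2,6-dimethylnon-5-en-1-ylidene}-3-methyloxolan-2-one | CC1C(O[Si](C)(C)C(C)(C)C)/C(=C\[C@@H](C)CC/C=C(\C)CCCc2coc(Cc3ccoc3)c2)OC1=O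
F5 | step 17 | (5E)-5-{(2S,5E)-9-[5-(furan-3-ylmethyl)furan-3-yl]-2,6-dimethylnon-5-en-1-ylidene}-4-hydroxy-3-methyloxolan-2-one | CC1C(O)/C(=C\[C@@H](C)CC/C=C(\C)CCCc2coc(Cc3ccoc3)c2)OC1=O
F6 | step 20 | (5E)-5-(iodomethylidene)-3-methyl-4-[2-(trimethylsilyl)ethoxy]furan-2(5H)-one | CC1=C(OCC[Si](C)(C)C)/C(=C\I)OC1=O
F7 | step 20 | (5E)-5-{(2S,5E)-9-[5-(furan-3-ylmethyl)furan-3-yl]-2,6-dimethylnon-5-en-1-ylidene}-3-methyl-4-[2-(trimethylsilyl)ethoxy]furan-2(5H)-one | CC1=C(OCC[Si](C)(C)C)/C(=C\[C@@H](C)CC/C=C(\C)CCCc2coc(Cc3ccoc3)c2)OC1=O
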